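## Analysis of the target

The target is a 3-substituted isocoumarin. Benzo ring A (C4a to C8a) carries chlorine at C5 and hydroxyls at C6 and C8; pyranone ring B (C1, O2, C3, C4, C4a, C8a) has only hydrogen at C4; C3 carries a (1E,3E)-butadienyl chain (C1'' to C4'', counted from C3) that ends at C2' of an oxolane, ring C (O1', C2' to C5'). Ring C holds the only stereocentres, C2'(S), C3'(S) and C5'(R). The dienyl group, the hydroxyl and the methyl group lie on one face, so O–C5' and O–C3' are 1,3-anti in an open-chain precursor, and the 2,3-cis arrangement is the less stable one. C2' is an ether carbon at the end of a diene conjugated with the enol lactone, so acid can ionise and epimerise it, and a ring C aldehyde used to grow the chain can epimerise by enolisation. Other sensitive groups are the E,E-diene, the enol lactone (base) and the free chlororesorcinol (oxidation, electrophiles at C7). The difficulty is to join a fully regiodefined, electron-rich ring A to a stereodefined ring C across the diene and to close ring B without disturbing C2' or the alkene geometry. The strategy rests on one feature: the carbon that becomes C8a bears the carboxyl carbon C1 and has a single free ortho position, the future C4a next to the chlorinated C5, while the other ortho carbon (C8) is oxygenated. Because C4 bears only hydrogen, a one-carbon carbene donor that carries the acyl group (C3 with the whole side chain) can supply C4 and C3 in one carboxylate-directed C–H annulation.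

## Retrosynthetic reasoning

**21 to 20.** The last operation only removes protecting groups. The phenols are masked as methoxymethyl ethers: the one ortho to the carboxyl group must neither bind the metal as a salicylate nor migrate to the carboxylate, and it must leave under mild acid. The C3' hydroxyl is a tert-butyldimethylsilyl ether that survives base, acylation and the metal step and falls to the same acid.

**20 to 18 and 15 (key disconnection).** The bonds C4a–C4 and O2–C3 are cut. This is the only cut that uses ring A as bought, with chlorine and both oxygens in place and no halide or benzylic carbon to install on a pentasubstituted arene. It also brings ring C and the finished diene in as one piece, so no stereochemical or olefin chemistry follows the union. The forward reaction has to metalate the one ortho C–H bond of 18 next to chlorine, transfer the ylide carbon of 15 to the aryl–metal bond faster than the diene can react, and then lactonise and dehydrate the keto acid 19.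

**15 to 12 and 13 (through 14).** The C3–C4 bond is cut between the ketone carbon and the ylide carbon. The methylide made from 13 is acylated by acid chloride 14. An acid chloride is required because the same methylide would add in conjugate fashion to a dienoate ester.

**12 to 11 to 9 and 10.** The C3''=C4'' double bond is cut. The four-carbon phosphonate 10 brings C1'' to C3'' and the carboxyl carbon (the future C3). The aldehyde carbon of 9 is C4''. The olefination sets the new E alkene and 10 carries the other.

**9 back to 4.** Aldehyde 9 comes from alcohol 8, and 8 from iodide 6 by oxygen-for-iodine exchange. Then the O1'–C2' bond is cut: the hydroxyl on C5' of diol 4 adds to the terminal alkene under electrophilic activation to give 5. This direction of closure was chosen because the allylic C3' hydroxyl steers the electrophile to give the 2,3-cis product, and C5' is already fixed, so the whole all-cis ring follows from the anti diol.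

**4 to 3 to 2 to 1.** C3' is set by a hydroxyl-directed anti reduction of β-hydroxy enone 3. The C3'–C2' bond comes from addition of a vinyl nucleophile to amide 2. Ester 1 supplies the C5' carbinol, the methyl group, C4' and the acyl carbon that becomes C3', which is shorter than opening a chiral epoxide with an acyl anion equivalent.

**18 to 17 to 16.** Exhaustive methoxymethylation of the commercial acid 16, then selective saponification of the acetal ester.

## Alternatives that were turned down

**Alternative 1: ring A by cycloaddition and aromatisation.** Ring A itself is cut across C5–C4a and C8–C8a. In the forward direction the chlorinated bis(silyl enol ether) A2 adds across one double bond of the allenic diester A3, and elimination aromatises the adduct to the homophthalate A1, which carries chlorine, both hydroxyls, the C1 ester and the acetate arm (C4 and the future C3).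
- For: the polarity of the two partners fixes all six substituents, no transition metal is needed, and the doubt about metalating a hindered C–H bond does not arise. On certainty of the arene pattern this plan is stronger.
- Against: it builds a ring that can be bought with the same substituents (16). A1 is still far from 21: its two esters must be told apart, the aliphatic ester carbon must be turned into C3 bearing the dienyl chain by a dienyl organometallic fragment of ring C, and then ring B must be lactonised. The ring C work is at least as long as here, and A2 is moisture-sensitive.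
- Comparison: the chosen plan closes ring B and joins the halves in one step from a two-step arene, and is several steps shorter.

**Alternative 2: late cycloetherification of a dienyl epoxide.** The O1'–C2' bond is cut last. A zerovalent palladium catalyst ionises the trans dienyl epoxide A5 with inversion, the free C5' hydroxyl attacks C2' anti to the metal (net retention), and the epoxide oxygen becomes the C3' hydroxyl, giving the bis-silyl ether A4; fluoride then gives 21.
- For: the fragile 2,3-cis centre C2' is made at the very end and never meets base or the ring B chemistry; no epimerisable ring C aldehyde is needed; the silyl phenol ethers leave under near-neutral fluoride. On protection of C2' and mildness of the endgame it is stronger.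
- Against: A5 needs the complete isocoumarin, the diene, a stereodefined trans epoxide and the carbinol in one acyclic, labile molecule, which makes its synthesis longer. The ionised species is an extended pentadienyl–palladium, so oxygen can also attack C3'' or C1'' to give larger rings, and σ–π interconversion can scramble C2' and the alkene geometry. Ring B must still be made by some other method.
- Comparison: its key step has to answer regiochemistry, configuration and geometry at once, whereas the chosen key step only has to answer chemoselectivity, with ring C set beforehand by a substrate-controlled cyclisation.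

**Alternative 3: three-component carbonylative union.** C4–C3 and C3–C1'' are cut, with C3 coming from carbon monoxide A9. The benzylic bromide A7 adds oxidatively to zerovalent palladium, A9 inserts, the dienylstannane A8 transmetalates, and reductive elimination gives keto ester A6 (the ester analogue of 19), which is lactonised and deprotected.
- For: two C–C bonds are made under neutral, mild conditions; the diene geometry is stored in A8; no hindered C–H bond is activated. The bond-forming event is at least as reliable as the chosen one.
- Against: both partners cost more. A7 needs regioselective chlorination and benzylic bromination of an electron-rich arene that also brominates on the ring. A8 needs a stereodefined stannyl diene built from aldehyde 9 in extra steps. Stoichiometric tin and A9 must be handled, and direct coupling without insertion competes.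
- Comparison: convergence is similar and the chemical risk in its key step is lower, but the chosen plan uses a commercial acid in two steps, an acyl donor made by simple acylation, and no tin.

Key step: step 13

## Route

Remark: ethyl (3R)-3-hydroxybutanoate is used as the source of C5' because its acyl carbon becomes C3' directly; compounds 1, 10, 13 and 16 are taken to be commercial.

Step 1
Reactants: 1 ethyl (3R)-3-hydroxybutanoate
Product: 2 (3R)-3-hydroxy-N-methoxy-N-methylbutanamide
Conditions: MeNH(OMe)·HCl, i-PrMgCl, THF, −20 → 0 °C
Reagents that add atoms: N,O-dimethylhydroxylamine hydrochloride, CNOC.Cl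
Why: Aminolysis of the ester by the magnesium amide of the hydroxylamine (Weinreb amide formation); the free hydroxyl is carried as its magnesium alkoxide and the C5' centre is not touched.

Step 2
Reactants: 2 (3R)-3-hydroxy-N-methoxy-N-methylbutanamide
Product: 3 (5R)-5-hydroxyhex-1-en-3-one
Conditions: CH2=CHMgBr (excess), THF, −78 → 0 °C; inverse quench into cold aq. HCl
Reagents that add atoms: vinylmagnesium bromide, C=C[Mg]Br
Why: Weinreb ketone synthesis; the chelated tetrahedral intermediate prevents double addition, and the cold acidic quench protonates the released hydroxylamine so that it cannot add to the vinyl ketone.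

Step 3
Reactants: 3 (5R)-5-hydroxyhex-1-en-3-one
Product: 4 (2R,4S)-hex-5-ene-2,4-diol
Conditions: Me4NBH(OAc)3, MeCN/AcOH, −30 °C
Reagents that add atoms: none
Why: Evans–Saksena reduction; the C5' hydroxyl exchanges onto boron and delivers hydride intramolecularly through a chair transition state, which sets C3' as S, anti to C5', and reduces only the carbonyl of the enone.

Step 4
Reactants: 4 (2R,4S)-hex-5-ene-2,4-diol
Product: 5 (2R,3S,5R)-2-(iodomethyl)-5-methyloxolan-3-ol
Conditions: I2, NaHCO3, MeCN, 0 °C
Reagents that add atoms: iodine, II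
Why: Iodoetherification, 5-exo-trig, by the C5' hydroxyl; pent-4-ene-1,3-diols are known to cyclise to give the 2,3-cis product, so the allylic C3' hydroxyl sets C2' and, with C5' fixed, the ring is all-cis.

Step 5
Reactants: 5 (2R,3S,5R)-2-(iodomethyl)-5-methyloxolan-3-ol
Product: 6 tert-butyl{[(2R,3S,5R)-2-(iodomethyl)-5-methyloxolan-3-yl]oxy}dimethylsilane
Conditions: TBSOTf, 2,6-lutidine, CH2Cl2, −78 → 0 °C
Reagents that add atoms: tert-butyldimethylsilyl trifluoromethanesulfonate, CC(C)(C)[Si](C)(C)OS(=O)(=O)C(F)(F)F
Why: Silylation of a hindered secondary alcohol with the silyl triflate; the primary iodide is inert to these conditions.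

Step 6
Reactants: 6 tert-butyl{[(2R,3S,5R)-2-(iodomethyl)-5-methyloxolan-3-yl]oxy}dimethylsilane
Product: 8 [(2S,3S,5R)-3-{[tert-butyl(dimethyl)silyl]oxy}-5-methyloxolan-2-yl]methanol, via primary acetate 7 (not isolated)
Conditions: CsOAc, 18-crown-6, DMF, 70 °C; then K2CO3, MeOH, 0 °C
Reagents that add atoms: cesium acetate, CC(=O)[O-].[Cs+]
Why: SN2 displacement of the primary iodide by the crown-activated acetate, then methanolysis of the acetate in the same flask; no stereocentre takes part.

Step 7
Reactants: 8 [(2S,3S,5R)-3-{[tert-butyl(dimethyl)silyl]oxy}-5-methyloxolan-2-yl]methanol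
Product: 9 (2R,3S,5R)-3-{[tert-butyl(dimethyl)silyl]oxy}-5-methyloxolane-2-carbaldehyde
Conditions: Dess–Martin periodinane, NaHCO3, CH2Cl2, 0 → 23 °C; used without chromatography
Reagents that add atoms: none
Why: Dess–Martin oxidation under buffered, non-basic conditions, which should leave the epimerisable cis C2' centre intact.

Step 8
Reactants: 9 (2R,3S,5R)-3-{[tert-butyl(dimethyl)silyl]oxy}-5-methyloxolane-2-carbaldehyde; 10 ethyl (2E)-4-(diethoxyphosphoryl)but-2-enoate
Product: 11 ethyl (2E,4E)-5-[(2S,3S,5R)-3-{[tert-butyl(dimethyl)silyl]oxy}-5-methyloxolan-2-yl]penta-2,4-dienoate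
Conditions: 10, LiN(SiMe3)2, THF, −78 °C; then 9, −78 → 0 °C
Reagents that add atoms: none
Why: Vinylogous Horner–Wadsworth–Emmons olefination; the stabilised phosphonate anion gives the E alkene and adds at −78 °C faster than it can enolise the aldehyde, so C2' should keep its configuration.

Step 9
Reactants: 11 ethyl (2E,4E)-5-[(2S,3S,5R)-3-{[tert-butyl(dimethyl)silyl]oxy}-5-methyloxolan-2-yl]penta-2,4-dienoate
Product: 12 (2E,4E)-5-[(2S,3S,5R)-3-{[tert-butyl(dimethyl)silyl]oxy}-5-methyloxolan-2-yl]penta-2,4-dienoic acid
Conditions: LiOH, THF/MeOH/H2O, 23 °C; then cold 0.5 M HCl to pH 4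
Reagents that add atoms: lithium hydroxide, [Li+].[OH-]
Why: Saponification; the secondary silyl ether and the diene are stable to aqueous hydroxide, and C2' is no longer adjacent to a carbonyl group.

Step 10
Reactants: 12 (2E,4E)-5-[(2S,3S,5R)-3-{[tert-butyl(dimethyl)silyl]oxy}-5-methyloxolan-2-yl]penta-2,4-dienoic acid; 13 trimethylsulfoxonium iodide
Product: 15 (3E,5E)-6-[(2S,3S,5R)-3-{[tert-butyl(dimethyl)silyl]oxy}-5-methyloxolan-2-yl]-1-[dimethyl(oxo)-λ6-sulfanylidene]hexa-3,5-dien-2-one, via dienoyl chloride 14 (not isolated)
Conditions: 1-chloro-N,N,2-trimethylprop-1-en-1-amine, CH2Cl2, 0 °C; solution added to the methylide from 13 and KOt-Bu (THF, reflux, then 0 °C), 0 °C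
Reagents that add atoms: 1-chloro-N,N,2-trimethylprop-1-en-1-amine, CC(C)=C(Cl)N(C)C (supplies the chlorine of 14 only; all heavy atoms of 15 come from 12 and 13)
Why: The α-chloroenamine (Ghosez reagent) makes the acid chloride without free HCl, and C-acylation of dimethylsulfoxonium methylide, with a second equivalent as base, gives the stabilised β-keto ylide; the acyl chloride carbonyl is attacked much faster than the diene, which is why an ester is not used.

Step 11
Reactants: 16 5-chloro-2,4-dihydroxybenzoic acid
Product: 17 methoxymethyl 5-chloro-2,4-bis(methoxymethoxy)benzoate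
Conditions: NaH, MOMCl, DMF, 0 → 23 °C
Reagents that add atoms: chloromethyl methyl ether, COCCl
Why: Exhaustive O-alkylation of the carboxylate and both phenoxides (Williamson type); sodium hydride also deprotonates the hydrogen-bonded ortho hydroxyl.

Step 12
Reactants: 17 methoxymethyl 5-chloro-2,4-bis(methoxymethoxy)benzoate
Product: 18 5-chloro-2,4-bis(methoxymethoxy)benzoic acid
Conditions: LiOH, THF/MeOH/H2O, 23 °C; then cold 0.5 M HCl to pH 4
Reagents that add atoms: lithium hydroxide, [Li+].[OH-]
Why: Saponification of the acetal ester; the aryl methoxymethyl ethers are stable to base and to the brief, cold, weakly acidic work-up.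

Step 13
Reactants: 18 5-chloro-2,4-bis(methoxymethoxy)benzoic acid; 15 (3E,5E)-6-[(2S,3S,5R)-3-{[tert-butyl(dimethyl)silyl]oxy}-5-methyloxolan-2-yl]-1-[dimethyl(oxo)-λ6-sulfanylidene]hexa-3,5-dien-2-one
Product: 20 3-{(1E,3E)-4-[(2S,3S,5R)-3-{[tert-butyl(dimethyl)silyl]oxy}-5-methyloxolan-2-yl]buta-1,3-dien-1-yl}-5-chloro-6,8-bis(methoxymethoxy)-1H-isochromen-1-one, via keto acid 19 (not isolated)
Conditions: [Cp*RhCl2]2 (cat.), AgSbF6 (cat.), NaOAc (cat.), 4 Å molecular sieves, ClCH2CH2Cl, 80 °C; 18 in excess
Reagents that add atoms: none
Why: The carboxylate of 18 binds the cationic Cp* complex of trivalent rhodium and acetate-assisted concerted metalation–deprotonation at the only ortho C–H bond gives a five-membered rhodacycle. The ylide carbon of 15 coordinates, dimethyl sulfoxide leaves to give a rhodium carbene, and migratory insertion into the aryl–rhodium bond forms C4a–C4. Protodemetalation by the excess acid releases keto acid 19 and returns the catalyst without any change of oxidation state, so no oxidant is needed. Ring B then closes by 6-exo-trig addition of the carboxyl oxygen to the C3 ketone (O2–C3), and dehydration across C3–C4 gives the enol lactone conjugated with the diene. The closest known reaction is the carboxylate-directed annulation of benzoic acids with α-acyl sulfoxonium ylides to 3-substituted isocoumarins; the dienoyl ylide is a new member of that class. No stereocentre is formed, and those of ring C are remote spectators. Site selectivity is secured by the substrate, since the second ortho carbon bears oxygen and the aryl chloride is inert to trivalent rhodium. Chemoselectivity relies on the ylide carbon binding the metal much faster than the electron-poor diene, and the acetate buffer is there to protect the acetal and silyl ethers.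

Step 14
Reactants: 20 3-{(1E,3E)-4-[(2S,3S,5R)-3-{[tert-butyl(dimethyl)silyl]oxy}-5-methyloxolan-2-yl]buta-1,3-dien-1-yl}-5-chloro-6,8-bis(methoxymethoxy)-1H-isochromen-1-one
Product: 21 5-chloro-6,8-dihydroxy-3-{(1E,3E)-4-[(2S,3S,5R)-3-hydroxy-5-methyloxolan-2-yl]buta-1,3-dien-1-yl}-1H-isochromen-1-one
Conditions: HCl (2 M in MeOH)/THF, 0 → 23 °C
Reagents that add atoms: none
Why: Acid-catalysed acetal exchange with methanol frees both phenols, and the same acid methanolyses the secondary silyl ether; methanol traps the methoxymethyl cation before it can alkylate C7.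

## Compound list

1 | ethyl (3R)-3-hydroxybutanoate | CCOC(=O)C[C@@H](C)O | starting material
2 | (3R)-3-hydroxy-N-methoxy-N-methylbutanamide | CON(C)C(=O)C[C@@H](C)O | intermediate
3 | (5R)-5-hydroxyhex-1-en-3-one | C=CC(=O)C[C@@H](C)O | intermediate
4 | (2R,4S)-hex-5-ene-2,4-diol | C=C[C@@H](O)C[C@@H](C)O | intermediate
5 | (2R,3S,5R)-2-(iodomethyl)-5-methyloxolan-3-ol | C[C@@H]1C[C@H](O)[C@H](CI)O1 | intermediate
6 | tert-butyl{[(2R,3S,5R)-2-(iodomethyl)-5-methyloxolan-3-yl]oxy}dimethylsilane | C[C@@H]1C[C@H](O[Si](C)(C)C(C)(C)C)[C@H](CI)O1 | intermediate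
7 | [(2S,3S,5R)-3-{[tert-butyl(dimethyl)silyl]oxy}-5-methyloxolan-2-yl]methyl acetate | C[C@@H]1C[C@H](O[Si](C)(C)C(C)(C)C)[C@H](COC(C)=O)O1 | intermediate
8 | [(2S,3S,5R)-3-{[tert-butyl(dimethyl)silyl]oxy}-5-methyloxolan-2-yl]methanol | C[C@@H]1C[C@H](O[Si](C)(C)C(C)(C)C)[C@H](CO)O1 | intermediate
9 | (2R,3S,5R)-3-{[tert-butyl(dimethyl)silyl]oxy}-5-methyloxolane-2-carbaldehyde | C[C@@H]1C[C@H](O[Si](C)(C)C(C)(C)C)[C@H](C=O)O1 | intermediate
10 | ethyl (2E)-4-(diethoxyphosphoryl)but-2-enoate (triethyl 4-phosphonocrotonate) | CCOC(=O)/C=C/CP(=O)(OCC)OCC | starting material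
11 | ethyl (2E,4E)-5-[(2S,3S,5R)-3-{[tert-butyl(dimethyl)silyl]oxy}-5-methyloxolan-2-yl]penta-2,4-dienoate | CCOC(=O)/C=C/C=C/[C@@H]1O[C@H](C)C[C@@H]1O[Si](C)(C)C(C)(C)C | intermediate
12 | (2E,4E)-5-[(2S,3S,5R)-3-{[tert-butyl(dimethyl)silyl]oxy}-5-methyloxolan-2-yl]penta-2,4-dienoic acid | OC(=O)/C=C/C=C/[C@@H]1O[C@H](C)C[C@@H]1O[Si](C)(C)C(C)(C)C | intermediate
13 | trimethylsulfoxonium iodide | C[S+](C)(C)=O.[I-] | starting material
14 | (2E,4E)-5-[(2S,3S,5R)-3-{[tert-butyl(dimethyl)silyl]oxy}-5-methyloxolan-2-yl]penta-2,4-dienoyl chloride | O=C(Cl)/C=C/C=C/[C@@H]1O[C@H](C)C[C@@H]1O[Si](C)(C)C(C)(C)C | intermediate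
15 | (3E,5E)-6-[(2S,3S,5R)-3-{[tert-butyl(dimethyl)silyl]oxy}-5-methyloxolan-2-yl]-1-[dimethyl(oxo)-λ6-sulfanylidene]hexa-3,5-dien-2-one | CS(C)(=O)=CC(=O)/C=C/C=C/[C@@H]1O[C@H](C)C[C@@H]1O[Si](C)(C)C(C)(C)C | intermediate
16 | 5-chloro-2,4-dihydroxybenzoic acid | O=C(O)c1cc(Cl)c(O)cc1O | starting material
17 | methoxymethyl 5-chloro-2,4-bis(methoxymethoxy)benzoate | COCOC(=O)c1cc(Cl)c(OCOC)cc1OCOC | intermediate
18 | 5-chloro-2,4-bis(methoxymethoxy)benzoic acid | COCOc1cc(OCOC)c(C(=O)O)cc1Cl | intermediate
19 | 2-{(3E,5E)-6-[(2S,3S,5R)-3-{[tert-butyl(dimethyl)silyl]oxy}-5-methyloxolan-2-yl]-2-oxohexa-3,5-dien-1-yl}-3-chloro-4,6-bis(methoxymethoxy)benzoic acid | COCOc1cc(OCOC)c(C(=O)O)c(CC(=O)/C=C/C=C/[C@@H]2O[C@H](C)C[C@@H]2O[Si](C)(C)C(C)(C)C)c1Cl | intermediate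
20 | 3-{(1E,3E)-4-[(2S,3S,5R)-3-{[tert-butyl(dimethyl)silyl]oxy}-5-methyloxolan-2-yl]buta-1,3-dien-1-yl}-5-chloro-6,8-bis(methoxymethoxy)-1H-isochromen-1-one | COCOc1cc(OCOC)c2c(=O)oc(/C=C/C=C/[C@@H]3O[C@H](C)C[C@@H]3O[Si](C)(C)C(C)(C)C)cc2c1Cl | intermediate
21 | 5-chloro-6,8-dihydroxy-3-{(1E,3E)-4-[(2S,3S,5R)-3-hydroxy-5-methyloxolan-2-yl]buta-1,3-dien-1-yl}-1H-isochromen-1-one | C[C@@H]1C[C@H](O)[C@H](/C=C/C=C/c2cc3c(Cl)c(O)cc(O)c3c(=O)o2)O1 | target

## Step count and risk

Total: 14 steps. Longest linear sequence: 12 steps (steps 1 to 10, 13 and 14); the arene branch is steps 11 and 12.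

**Step 13 (key step).** Three things are most likely to go wrong. Metalation may be slow at a C–H bond flanked by the carboxylate and chlorine. The aryl–rhodium intermediate may be captured by the electron-poor diene of 15 or of 20 (conjugate addition or stalled turnover) in place of carbene transfer. The ortho acetal ether may be lost under the Lewis-acidic conditions, or cyclodehydration of 19 may stay incomplete. The fallback keeps the diene away from the metal and completes it by olefination afterwards; it sets out from 18 and 9 and returns at 20. The methylide from 13 is acylated by commercial methyl {[tert-butyl(dimethyl)silyl]oxy}acetate to the glycolyl sulfoxonium ylide F1. F1 is annulated with 18 under the conditions of step 13, a saturated acyl ylide being the best-precedented case, to the 3-(silyloxymethyl)isocoumarin F2. Bu4NF gives the 3-(hydroxymethyl)isocoumarin F3, CBr4/PPh3 the 3-(bromomethyl)isocoumarin F4, and P(OEt)3 at 110 °C the isocoumarin-3-ylmethyl phosphonate F5. Aldehyde 9 and Ph3P=CHCHO give the ring C enal F6 without base. Deprotonated F5 (LiN(SiMe3)2, THF, −78 °C) condenses with F6 in a Horner–Wadsworth–Emmons reaction that forms C1''=C2'' and gives 20.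

**Step 2.** The hydroxy vinyl ketone may be lost through conjugate addition of the liberated hydroxylamine or through oligomerisation during work-up. The fallback uses an alkyne as a masked vinyl group; it sets out from 2 and returns at 4. LiC≡CSiMe3 adds to 2 to give the silyl ynone F7, Me4NBH(OAc)3 reduces it to the anti silyl alkynediol F8, K2CO3 in MeOH gives the terminal alkynediol F9, and H2 over Pd/CaCO3 poisoned with Pb(OAc)2 and quinoline gives 4.

**Step 6.** Substitution at the β-branched, β-oxygenated primary carbon may be slow, elimination to the exocyclic enol ether may compete, and the silyl group may migrate to the new primary alkoxide during methanolysis. The fallback closes ring C through an epoxide and so avoids the iodide; it sets out from 4 and returns at 8. Sharpless epoxidation of 4 (Ti(Oi-Pr)4, L-(+)-diisopropyl tartrate, t-BuOOH, matched case) gives the erythro epoxy diol F10. Camphorsulfonic acid closes it by 5-exo attack of the C5' hydroxyl with inversion at C2' to the oxolane diol F11. TBSOTf/2,6-lutidine gives the bis-silyl ether F12, and HF·pyridine in THF/pyridine at 0 °C removes the primary silyl group to give 8.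

**Step 8.** C2' may epimerise through enolisation of 9, the β-silyloxy group may be eliminated, and the E selectivity at the new alkene may be incomplete. The fallback avoids a basic carbanion; it sets out from 9 and returns at 11. Takai olefination (CrCl2, CHI3, THF) gives the (E)-vinyl iodide F13, and a Heck reaction with ethyl acrylate (Pd(OAc)2, K2CO3, Bu4NCl, DMF) gives 11 with both alkenes E.

**Step 14.** Acid may ionise the C2'–O1' bond, which would epimerise C2' to the more stable 2,3-trans isomer or lead to solvolysis, and the methoxymethyl cation may re-alkylate C7. The fallback separates the two deprotections and avoids protic acid; it sets out from 20 and returns at 21. HF·pyridine in THF/pyridine removes the silyl ether to give the bis(methoxymethyl) ether alcohol F14, and ZnBr2 with n-PrSH in CH2Cl2 at 0 °C cleaves both acetals within minutes, the thiol trapping the methoxymethyl cation, to give 21.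

## Further compounds

F1 | step 13 | 1-{[tert-butyl(dimethyl)silyl]oxy}-3-[dimethyl(oxo)-λ6-sulfanylidene]propan-2-one | CS(C)(=O)=CC(=O)CO[Si](C)(C)C(C)(C)C
F2 | step 13 | 3-({[tert-butyl(dimethyl)silyl]oxy}methyl)-5-chloro-6,8-bis(methoxymethoxy)-1H-isochromen-1-one | COCOc1cc(OCOC)c2c(=O)oc(CO[Si](C)(C)C(C)(C)C)cc2c1Cl
F3 | step 13 | 5-chloro-3-(hydroxymethyl)-6,8-bis(methoxymethoxy)-1H-isochromen-1-one | COCOc1cc(OCOC)c2c(=O)oc(CO)cc2c1Cl
F4 | step 13 | 3-(bromomethyl)-5-chloro-6,8-bis(methoxymethoxy)-1H-isochromen-1-one | COCOc1cc(OCOC)c2c(=O)oc(CBr)cc2c1Cl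
F5 | step 13 | diethyl {[5-chloro-6,8-bis(methoxymethoxy)-1-oxo-1H-isochromen-3-yl]methyl}phosphonate | CCOP(=O)(Cc1cc2c(Cl)c(OCOC)cc(OCOC)c2c(=O)o1)OCC
F6 | step 13 | (2E)-3-[(2S,3S,5R)-3-{[tert-butyl(dimethyl)silyl]oxy}-5-methyloxolan-2-yl]prop-2-enal | O=C/C=C/[C@@H]1O[C@H](C)C[C@@H]1O[Si](C)(C)C(C)(C)C
F7 | step 2 | (5R)-5-hydroxy-1-(trimethylsilyl)hex-1-yn-3-one | C[C@@H](O)CC(=O)C#C[Si](C)(C)C
F8 | step 2 | (3S,5R)-1-(trimethylsilyl)hex-1-yne-3,5-diol | C[C@@H](O)C[C@H](O)C#C[Si](C)(C)C
F9 | step 2 | (3S,5R)-hex-1-yne-3,5-diol | C[C@@H](O)C[C@H](O)C#C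
F10 | step 6 | (1S,3R)-1-[(2R)-oxiran-2-yl]butane-1,3-diol | C[C@@H](O)C[C@H](O)[C@H]1CO1
F11 | step 6 | (2S,3S,5R)-2-(hydroxymethyl)-5-methyloxolan-3-ol | C[C@@H]1C[C@H](O)[C@H](CO)O1
F12 | step 6 | tert-butyl{[(2S,3S,5R)-3-{[tert-butyl(dimethyl)silyl]oxy}-5-methyloxolan-2-yl]methoxy}dimethylsilane | C[C@@H]1C[C@H](O[Si](C)(C)C(C)(C)C)[C@H](CO[Si](C)(C)C(C)(C)C)O1
F13 | step 8 | tert-butyl{[(2S,3S,5R)-2-[(E)-2-iodoethenyl]-5-methyloxolan-3-yl]oxy}dimethylsilane | I/C=C/[C@@H]1O[C@H](C)C[C@@H]1O[Si](C)(C)C(C)(C)C
F14 | step 14 | 5-chloro-3-{(1E,3E)-4-[(2S,3S,5R)-3-hydroxy-5-methyloxolan-2-yl]buta-1,3-dien-1-yl}-6,8-bis(methoxymethoxy)-1H-isochromen-1-one | C[C@@H]1C[C@H](O)[C@H](/C=C/C=C/c2cc3c(Cl)c(OCOC)cc(OCOC)c3c(=O)o2)O1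
A1 | alternative 1 | methyl 3-chloro-4,6-dihydroxy-2-(2-methoxy-2-oxoethyl)benzoate | COC(=O)Cc1c(Cl)c(O)cc(O)c1C(=O)OC
A2 | alternative 1 | 4-chloro-1-methoxy-1,3-bis(trimethylsilyloxy)buta-1,3-diene | COC(O[Si](C)(C)C)=CC(O[Si](C)(C)C)=CCl
A3 | alternative 1 | dimethyl penta-2,3-dienedioate | COC(=O)C=C=CC(=O)OC
A4 | alternative 2 | 6,8-bis{[tert-butyl(dimethyl)silyl]oxy}-5-chloro-3-{(1E,3E)-4-[(2S,3S,5R)-3-hydroxy-5-methyloxolan-2-yl]buta-1,3-dien-1-yl}-1H-isochromen-1-one | C[C@@H]1C[C@H](O)[C@H](/C=C/C=C/c2cc3c(Cl)c(O[Si](C)(C)C(C)(C)C)cc(O[Si](C)(C)C(C)(C)C)c3c(=O)o2)O1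
A5 | alternative 2 | 6,8-bis{[tert-butyl(dimethyl)silyl]oxy}-5-chloro-3-{(1E,3E)-4-{(2S,3S)-3-[(2R)-2-hydroxypropyl]oxiran-2-yl}buta-1,3-dien-1-yl}-1H-isochromen-1-one | C[C@@H](O)C[C@@H]1O[C@H]1/C=C/C=C/c1cc2c(Cl)c(O[Si](C)(C)C(C)(C)C)cc(O[Si](C)(C)C(C)(C)C)c2c(=O)o1
A6 | alternative 3 | methyl 2-{(3E,5E)-6-[(2S,3S,5R)-3-{[tert-butyl(dimethyl)silyl]oxy}-5-methyloxolan-2-yl]-2-oxohexa-3,5-dien-1-yl}-4,6-bis{[tert-butyl(dimethyl)silyl]oxy}-3-chlorobenzoate | COC(=O)c1c(O[Si](C)(C)C(C)(C)C)cc(O[Si](C)(C)C(C)(C)C)c(Cl)c1CC(=O)/C=C/C=C/[C@@H]2O[C@H](C)C[C@@H]2O[Si](C)(C)C(C)(C)C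
A7 | alternative 3 | methyl 2-(bromomethyl)-4,6-bis{[tert-butyl(dimethyl)silyl]oxy}-3-chlorobenzoate | COC(=O)c1c(O[Si](C)(C)C(C)(C)C)cc(O[Si](C)(C)C(C)(C)C)c(Cl)c1CBr
A8 | alternative 3 | tributyl{(1E,3E)-4-[(2S,3S,5R)-3-{[tert-butyl(dimethyl)silyl]oxy}-5-methyloxolan-2-yl]buta-1,3-dien-1-yl}stannane | CCCC[Sn](CCCC)(CCCC)/C=C/C=C/[C@@H]1O[C@H](C)C[C@@H]1O[Si](C)(C)C(C)(C)C
A9 | alternative 3 | carbon monoxide | [C-]#[O+]
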